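**Plan**

- Ring A is the phenol ring (C1 OH, C2 aryloxy, C3 and C6 Br); ring B is the 2,4-dibromophenyl ring. The retrosynthesis cuts, in order, the two C–Br bonds of ring B, the C1–O bond (traced back to a C1–B bond), the C6–Br bond (bromine returned to C1) and the C2–O ether bond.
- Enabling feature: C1 of ring A lies between the ether carbon C2 and the bromine-bearing C6, the best-stabilised aryl-anion site of that ring. A bromine placed at C1 of a symmetric 2,6-dibromophenyl phenyl ether can therefore be driven to C6 while lithium, then boron, then oxygen take its place at C1.
- Forward: the two rings are joined first through the ether oxygen (SNAr). Bromine migration with borate trapping, oxidation, acetylation, double bromination of ring B and deacetylation follow. No ring is formed at any stage.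
- Stereochemistry: the target has no stereocentre and its diaryl ether bonds rotate freely, so it is achiral and a single species; no stereocontrol is needed.

Key step: step 2

**Step 1**
Reactants: 1 1,3-dibromo-2-fluorobenzene; 2 phenol
Product: 3 1,3-dibromo-2-phenoxybenzene
Conditions: K2CO3 (2 equiv), NMP, 150 °C
Reagents that add atoms: none
Why: Nucleophilic aromatic substitution (SNAr) in which fluoride, the best SNAr leaving group and inductively activated by the two ortho bromines, is displaced by potassium phenoxide in a hot dipolar aprotic solvent, while the C–Br bonds stay inert in the absence of a transition metal.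

**Step 2**
Reactants: 3 1,3-dibromo-2-phenoxybenzene; 4 trimethyl borate
Product: 10 (3,6-dibromo-2-phenoxyphenyl)boronic acid, via (2,4-dibromo-3-phenoxyphenyl)lithium 5 (not isolated), via 1,2,4-tribromo-3-phenoxybenzene 6 (not isolated), via (3-bromo-2-phenoxyphenyl)lithium 7 (not isolated), via (3,6-dibromo-2-phenoxyphenyl)lithium 8 (not isolated), via lithium (3,6-dibromo-2-phenoxyphenyl)trimethoxyborate 9 (not isolated)
Conditions: LDA (1.1 equiv, commercial solution, added dropwise to 3), THF, −78 °C, 2 h; B(OMe)3 (1.5 equiv), −78 → 0 °C; 1 M HCl
Reagents that add atoms: trimethyl borate 4, COB(OC)OC; water, O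
Why: Base-catalysed halogen dance followed by borylation: LDA removes H6, which is ortho to the C1 bromine and further acidified by the meta aryloxy group and the para bromine, to give aryllithium 5. 5 takes bromine from C1 of still unmetalated 3 by lithium–bromine exchange, giving tribromide 6 and aryllithium 7; 6 then serves as the bromine shuttle, its C1 bromine being exchanged by 5 (which regenerates 6) or by 7 (which regenerates 3 for renewed deprotonation), each exchange releasing 8. The closest known reaction type is the LDA-induced bromine migration of 2-bromoaryl ethers and 2-bromofluoroarenes to 2-bromo-6-(alkoxy or fluoro)phenyllithiums that are then trapped by electrophiles. No ring closes and no stereocentre is formed. The step needs lithium to end at C1 and not at C4, C5 or on ring B: only C1 is flanked by both the ether oxygen and a bromine, so the reversible exchange manifold drains into 8, the symmetry of 3 makes both directions of the dance identical, and the bromine-free ring B offers neither a comparably acidic C–H bond nor an exchangeable halogen. Trimethyl borate at −78 °C captures 8 as borate 9 before lithium bromide can be lost to an aryne, and acidic work-up hydrolyses 9 to boronic acid 10.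

**Step 3**
Reactants: 10 (3,6-dibromo-2-phenoxyphenyl)boronic acid
Product: 11 3,6-dibromo-2-phenoxyphenol
Conditions: 30% aq H2O2, AcOH, THF, 0 °C → rt
Reagents that add atoms: hydrogen peroxide, OO
Why: Oxidative ipso-hydroxylation of an arylboronic acid (hydroperoxide adds to boron, the aryl group migrates from boron to oxygen, B–O hydrolysis follows) puts the hydroxyl exactly at C1, and the weakly acidic medium suppresses protodeboronation of the doubly ortho-substituted boronic acid.

**Step 4**
Reactants: 11 3,6-dibromo-2-phenoxyphenol
Product: 12 3,6-dibromo-2-phenoxyphenyl acetate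
Conditions: Ac2O (1.5 equiv), pyridine, DMAP (cat.), CH2Cl2, rt
Reagents that add atoms: acetic anhydride, CC(=O)OC(C)=O
Why: DMAP-catalysed O-acetylation of the phenol; the acetoxy group withdraws the oxygen lone pair from ring A, so that C4, para to the free hydroxyl in 11, is no longer the most nucleophilic site of the molecule.

**Step 5**
Reactants: 12 3,6-dibromo-2-phenoxyphenyl acetate
Product: 14 3,6-dibromo-2-(2,4-dibromophenoxy)phenyl acetate, via 3,6-dibromo-2-(4-bromophenoxy)phenyl acetate 13 (not isolated)
Conditions: Br2 (2.2 equiv), Fe powder (cat.), CH2Cl2, 0 °C → rt, dark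
Reagents that add atoms: bromine, BrBr
Why: Electrophilic aromatic bromination in which ring B, activated by the ether oxygen and free of deactivating groups, is brominated para and then ortho to oxygen, whereas ring A is deactivated by two bromines and the acetoxy group and is twisted out of conjugation with the ether oxygen by its two ortho substituents; each bromine deactivates ring B further, so two equivalents should stop at the 2,4-dibromide.

**Step 6**
Reactants: 14 3,6-dibromo-2-(2,4-dibromophenoxy)phenyl acetate
Product: 15 3,6-dibromo-2-(2,4-dibromophenoxy)phenol
Conditions: K2CO3 (2 equiv), MeOH, rt; 1 M HCl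
Reagents that add atoms: none
Why: Base-mediated transesterification (methanolysis) of the aryl acetate, fast because the polybrominated phenoxide is a good leaving group, while the aryl bromides and the diaryl ether are inert to carbonate in methanol at room temperature.

**Compound list**

1 | 1,3-dibromo-2-fluorobenzene | Fc1c(Br)cccc1Br | starting material
2 | phenol | Oc1ccccc1 | starting material
3 | 1,3-dibromo-2-phenoxybenzene | Brc1cccc(Br)c1Oc1ccccc1 | intermediate
4 | trimethyl borate | COB(OC)OC | starting material
5 | (2,4-dibromo-3-phenoxyphenyl)lithium | [Li]c1ccc(Br)c(Oc2ccccc2)c1Br | intermediate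
6 | 1,2,4-tribromo-3-phenoxybenzene | Brc1ccc(Br)c(Oc2ccccc2)c1Br | intermediate
7 | (3-bromo-2-phenoxyphenyl)lithium | [Li]c1cccc(Br)c1Oc1ccccc1 | intermediate
8 | (3,6-dibromo-2-phenoxyphenyl)lithium | [Li]c1c(Br)ccc(Br)c1Oc1ccccc1 | intermediate
9 | lithium (3,6-dibromo-2-phenoxyphenyl)trimethoxyborate | [Li+].CO[B-](OC)(OC)c1c(Br)ccc(Br)c1Oc1ccccc1 | intermediate
10 | (3,6-dibromo-2-phenoxyphenyl)boronic acid | OB(O)c1c(Br)ccc(Br)c1Oc1ccccc1 | intermediate
11 | 3,6-dibromo-2-phenoxyphenol | Oc1c(Br)ccc(Br)c1Oc1ccccc1 | intermediate
12 | 3,6-dibromo-2-phenoxyphenyl acetate | CC(=O)Oc1c(Br)ccc(Br)c1Oc1ccccc1 | intermediate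
13 | 3,6-dibromo-2-(4-bromophenoxy)phenyl acetate | CC(=O)Oc1c(Br)ccc(Br)c1Oc1ccc(Br)cc1 | intermediate
14 | 3,6-dibromo-2-(2,4-dibromophenoxy)phenyl acetate | CC(=O)Oc1c(Br)ccc(Br)c1Oc1ccc(Br)cc1Br | intermediate
15 | 3,6-dibromo-2-(2,4-dibromophenoxy)phenol | Oc1c(Br)ccc(Br)c1Oc1ccc(Br)cc1Br | target

**Totals**

Total step count: 6. Longest linear sequence: 6 steps (1 → 3 → 10 → 11 → 12 → 14 → 15).

**Steps most likely to fail**

Step 2. The bromine relay may stall, so that the kinetic aryllithium 5 is borylated instead of 8. The ortho-bromo aryllithiums may lose lithium bromide to an aryne if the temperature drifts, and the doubly ortho-substituted boronic acid may protodeboronate on work-up. The fallback builds the oxygenation pattern of ring A by two successive fluoride displacements and sets out from phenol 2. SNAr of 2 (one equivalent, K2CO3, DMSO, 80 °C) on commercially available 1,4-dibromo-2,3-difluorobenzene should give 1,4-dibromo-2-fluoro-3-phenoxybenzene F1. Sodium methoxide in DMSO at 100 °C should then displace the remaining fluoride to give 1,4-dibromo-2-methoxy-3-phenoxybenzene F2. BBr3 in CH2Cl2 should cleave the methyl ether while leaving the diaryl ether untouched, and the route is rejoined at phenol 11 before step 4.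

Step 5. Bromination may stall after the para bromine, the acetyl group may be lost under HBr and Lewis acid so that ring A is then brominated para to the freed hydroxyl, ring A may be attacked at C5 para to the ether oxygen, or ring B may be overbrominated. The fallback brings ring B in already brominated and sets out from 1. Sodium methoxide in DMSO should convert 1 into 1,3-dibromo-2-methoxybenzene F3 by SNAr. The same LDA-induced bromine migration with trapping by trimethyl borate 4 should give (3,6-dibromo-2-methoxyphenyl)boronic acid F4, and peroxide oxidation should give 3,6-dibromo-2-methoxyphenol F5. O-Arylation of F5 with bis(2,4-dibromophenyl)iodonium chloride F6 (from 1,3-dibromobenzene and iodyl sulfate in sulfuric acid, then chloride) in aqueous NaOH/dioxane at 80 °C should give 1,4-dibromo-2-(2,4-dibromophenoxy)-3-methoxybenzene F7 by ligand coupling at iodine(III). BBr3 in CH2Cl2 should cleave the methyl ether and deliver target 15 directly. Because the 3,6-dibromocatechol core is symmetric, it does not matter which of its two oxygens carries the aryl group.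

Step 1. Fluoride displacement at a carbon flanked by two bromines and activated only inductively may be sluggish, and the forcing temperature may erode the material through loss of bromide. The fallback replaces SNAr by a copper-catalysed Ullmann etherification and sets out from phenol 2. Coupling of 2 with commercially available 1,3-dibromo-2-iodobenzene (CuI, picolinic acid, K3PO4, DMSO, 90 °C) should engage the C–I bond in preference to the two C–Br bonds and give 3 directly, where the route is rejoined; no new compound is made on the way (F0).

**Further compounds**

F1 | step 2 | 1,4-dibromo-2-fluoro-3-phenoxybenzene | Fc1c(Br)ccc(Br)c1Oc1ccccc1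
F2 | step 2 | 1,4-dibromo-2-methoxy-3-phenoxybenzene | COc1c(Br)ccc(Br)c1Oc1ccccc1
F3 | step 5 | 1,3-dibromo-2-methoxybenzene | COc1c(Br)cccc1Br
F4 | step 5 | (3,6-dibromo-2-methoxyphenyl)boronic acid | COc1c(Br)ccc(Br)c1B(O)O
F5 | step 5 | 3,6-dibromo-2-methoxyphenol | COc1c(Br)ccc(Br)c1O
F6 | step 5 | bis(2,4-dibromophenyl)iodonium chloride | Brc1ccc([I+]c2ccc(Br)cc2Br)c(Br)c1.[Cl-]
F7 | step 5 | 1,4-dibromo-2-(2,4-dibromophenoxy)-3-methoxybenzene | COc1c(Br)ccc(Br)c1Oc1ccc(Br)cc1Br
F0 | step 1 | none | none
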